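**Assumption:** the target has no stereocentre and is achiral, so "single enantiomer" needs no stereocontrol. The one stereocentre that appears on the way (carbinol 15, racemic) is removed in the last step.

## Retrosynthetic overview

1. The target is gigantol and batatasin III joined by a CH2 bridge. The bridge is cut into an aryllithium on the gigantol ring (between its OH and OMe) and a benzaldehyde on the batatasin ring; the resulting carbinol is hydrogenolysed.
2. The gigantol half comes from directed ortho-metalation of a MOM-protected bibenzyl, itself made by B-alkyl Suzuki coupling of 2-methoxy-4-vinylphenol with a MOM-protected 3-bromo-5-methoxyphenol.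
3. The batatasin half comes from methyl orsellinate, whose C1 carbon becomes the bridge, by lateral lithiation/benzylation, then ester → alcohol → aldehyde.
4. No ring is formed: all four benzene rings are bought. One Pd/H2 operation removes the benzyl ethers and the carbinol OH, then acid removes the MOM group.

## Route

Step 1
Reactants: 1 3-bromo-5-methoxyphenol
Product: 2 1-bromo-3-methoxy-5-(methoxymethoxy)benzene
Conditions: NaH, MOMCl, THF, 0 °C → rt
Reagents that add atoms: chloromethyl methyl ether (MOMCl), COCCl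
Why: Williamson-type O-alkylation of the sodium phenoxide installs the MOM acetal that later acts as the directing group for ortho-metalation.

Step 2
Reactants: 3 2-methoxy-4-vinylphenol; 2 1-bromo-3-methoxy-5-(methoxymethoxy)benzene
Product: 5 2-methoxy-4-[2-[3-methoxy-5-(methoxymethoxy)phenyl]ethyl]phenol, via bis(9-BBN) adduct 4 (not isolated)
Conditions: 9-BBN (2.2 equiv), THF, 0 °C → rt; then 2, PdCl2(dppf) (3 mol%), 3 M aq NaOH, 65 °C; aq NH4Cl work-up
Reagents that add atoms: none
Why: anti-Markovnikov hydroboration of the styrene (the second equivalent of 9-BBN masks the phenol as a borinate that the base hydrolyses) followed by B-alkyl Suzuki–Miyaura coupling gives the bibenzyl directly.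

Step 3
Reactants: 6 methyl 2,4-dihydroxy-6-methylbenzoate (methyl orsellinate)
Product: 7 methyl 4-(benzyloxy)-2-hydroxy-6-methylbenzoate
Conditions: BnBr (1.05 equiv), K2CO3, acetone, reflux
Reagents that add atoms: benzyl bromide, BrCc1ccccc1
Why: regioselective Williamson etherification, because the 2-OH is hydrogen-bonded to the ester carbonyl and only the 4-OH is alkylated.

Step 4
Reactants: 7 methyl 4-(benzyloxy)-2-hydroxy-6-methylbenzoate
Product: 8 methyl 4-(benzyloxy)-2-methoxy-6-methylbenzoate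
Conditions: MeI (3 equiv), K2CO3, DMF, 55 °C
Reagents that add atoms: iodomethane, CI
Why: Williamson O-methylation of the chelated phenol under more forcing conditions.

Step 5
Reactants: 8 methyl 4-(benzyloxy)-2-methoxy-6-methylbenzoate; 9 3-(benzyloxy)benzyl bromide
Product: 11 methyl 4-(benzyloxy)-2-[2-[3-(benzyloxy)phenyl]ethyl]-6-methoxybenzoate, via benzylic lithium species 10 (not isolated)
Conditions: LDA (1.15 equiv), THF, −78 °C, 45 min; then 9, −78 → 0 °C
Reagents that add atoms: none
Why: lateral (benzylic) lithiation of the o-toluate gives an ester-stabilised anion that is alkylated by the benzylic bromide in an SN2 reaction.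

Step 6
Reactants: 11 methyl 4-(benzyloxy)-2-[2-[3-(benzyloxy)phenyl]ethyl]-6-methoxybenzoate
Product: 12 [4-(benzyloxy)-2-[2-[3-(benzyloxy)phenyl]ethyl]-6-methoxyphenyl]methanol
Conditions: LiAlH4, THF, 0 → 50 °C; Fieser work-up
Reagents that add atoms: none
Why: hydride reduction of the hindered ester to the primary benzylic alcohol, which benzyl and methyl ethers survive.

Step 7
Reactants: 12 [4-(benzyloxy)-2-[2-[3-(benzyloxy)phenyl]ethyl]-6-methoxyphenyl]methanol
Product: 13 4-(benzyloxy)-2-[2-[3-(benzyloxy)phenyl]ethyl]-6-methoxybenzaldehyde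
Conditions: activated MnO2 (15 equiv), CH2Cl2, rt
Reagents that add atoms: none
Why: neutral MnO2 oxidation of an electron-rich benzylic alcohol stops at the aldehyde and avoids acid, to which 12 is sensitive.

Step 8
Reactants: 5 2-methoxy-4-[2-[3-methoxy-5-(methoxymethoxy)phenyl]ethyl]phenol; 13 4-(benzyloxy)-2-[2-[3-(benzyloxy)phenyl]ethyl]-6-methoxybenzaldehyde
Product: 15 rac-[4-(benzyloxy)-2-[2-[3-(benzyloxy)phenyl]ethyl]-6-methoxyphenyl][4-[2-(4-hydroxy-3-methoxyphenyl)ethyl]-2-methoxy-6-(methoxymethoxy)phenyl]methanol, via dilithio species 14 (not isolated)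
Conditions: 5 (1.3 equiv), n-BuLi (2.0 equiv per 5), THF, 0 °C → rt, 2 h; then 13 (1.0 equiv), −78 → 0 °C; aq NH4Cl
Reagents that add atoms: none
Why: the first equivalent of base makes the lithium phenoxide (which shields that ring), the second effects directed ortho-metalation at the site flanked by OMOM and OMe, and 1,2-addition to the non-enolisable aldehyde gives the carbinol; its new stereocentre is racemic and is removed in step 9.

Step 9
Reactants: 15 rac-[4-(benzyloxy)-2-[2-[3-(benzyloxy)phenyl]ethyl]-6-methoxyphenyl][4-[2-(4-hydroxy-3-methoxyphenyl)ethyl]-2-methoxy-6-(methoxymethoxy)phenyl]methanol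
Product: 17 2-[[4-hydroxy-2-[2-(3-hydroxyphenyl)ethyl]-6-methoxyphenyl]methyl]-5-[2-(4-hydroxy-3-methoxyphenyl)ethyl]-3-methoxyphenol (target), via MOM ether 16 (not isolated)
Conditions: H2 (1 atm), 10% Pd/C, EtOAc–MeOH 1:1, AcOH (5%), rt; then conc. HCl (to ca. 0.5 M), 40 °C
Reagents that add atoms: none
Why: catalytic hydrogenolysis cleaves both benzyl ethers and the very electron-rich doubly benzylic C–OH bond, and acid-catalysed acetal methanolysis then removes the MOM group.

## Compound list

1 | 3-bromo-5-methoxyphenol | COc1cc(O)cc(Br)c1 | starting material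
2 | 1-bromo-3-methoxy-5-(methoxymethoxy)benzene | COCOc1cc(Br)cc(OC)c1 | intermediate
3 | 2-methoxy-4-vinylphenol | C=Cc1ccc(O)c(OC)c1 | starting material
4 | 9-[2-[4-(9-borabicyclo[3.3.1]nonan-9-yloxy)-3-methoxyphenyl]ethyl]-9-borabicyclo[3.3.1]nonane | COc1cc(CCB2C3CCCC2CCC3)ccc1OB1C2CCCC1CCC2 | intermediate (not isolated)
5 | 2-methoxy-4-[2-[3-methoxy-5-(methoxymethoxy)phenyl]ethyl]phenol | COCOc1cc(CCc2ccc(O)c(OC)c2)cc(OC)c1 | intermediate
6 | methyl 2,4-dihydroxy-6-methylbenzoate | COC(=O)c1c(C)cc(O)cc1O | starting material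
7 | methyl 4-(benzyloxy)-2-hydroxy-6-methylbenzoate | COC(=O)c1c(C)cc(OCc2ccccc2)cc1O | intermediate
8 | methyl 4-(benzyloxy)-2-methoxy-6-methylbenzoate | COC(=O)c1c(C)cc(OCc2ccccc2)cc1OC | intermediate
9 | 3-(benzyloxy)benzyl bromide | BrCc1cccc(OCc2ccccc2)c1 | starting material
10 | methyl 4-(benzyloxy)-2-(lithiomethyl)-6-methoxybenzoate | COC(=O)c1c(C[Li])cc(OCc2ccccc2)cc1OC | intermediate (not isolated)
11 | methyl 4-(benzyloxy)-2-[2-[3-(benzyloxy)phenyl]ethyl]-6-methoxybenzoate | COC(=O)c1c(CCc2cccc(OCc3ccccc3)c2)cc(OCc2ccccc2)cc1OC | intermediate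
12 | [4-(benzyloxy)-2-[2-[3-(benzyloxy)phenyl]ethyl]-6-methoxyphenyl]methanol | OCc1c(CCc2cccc(OCc3ccccc3)c2)cc(OCc2ccccc2)cc1OC | intermediate
13 | 4-(benzyloxy)-2-[2-[3-(benzyloxy)phenyl]ethyl]-6-methoxybenzaldehyde | O=Cc1c(CCc2cccc(OCc3ccccc3)c2)cc(OCc2ccccc2)cc1OC | intermediate
14 | lithium 4-[2-[4-lithio-3-methoxy-5-(methoxymethoxy)phenyl]ethyl]-2-methoxyphenoxide | COCOc1cc(CCc2ccc(O[Li])c(OC)c2)cc(OC)c1[Li] | intermediate (not isolated)
15 | rac-[4-(benzyloxy)-2-[2-[3-(benzyloxy)phenyl]ethyl]-6-methoxyphenyl][4-[2-(4-hydroxy-3-methoxyphenyl)ethyl]-2-methoxy-6-(methoxymethoxy)phenyl]methanol (racemic carbinol, no descriptor) | COCOc1cc(CCc2ccc(O)c(OC)c2)cc(OC)c1C(O)c1c(CCc2cccc(OCc3ccccc3)c2)cc(OCc2ccccc2)cc1OC | intermediate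
16 | 3-[2-(3-hydroxyphenyl)ethyl]-4-[[4-[2-(4-hydroxy-3-methoxyphenyl)ethyl]-2-methoxy-6-(methoxymethoxy)phenyl]methyl]-5-methoxyphenol | COCOc1cc(CCc2ccc(O)c(OC)c2)cc(OC)c1Cc1c(CCc2cccc(O)c2)cc(O)cc1OC | intermediate (not isolated)
17 | 2-[[4-hydroxy-2-[2-(3-hydroxyphenyl)ethyl]-6-methoxyphenyl]methyl]-5-[2-(4-hydroxy-3-methoxyphenyl)ethyl]-3-methoxyphenol (achiral) | COc1cc(CCc2cc(O)c(Cc3c(CCc4cccc(O)c4)cc(O)cc3OC)c(OC)c2)ccc1O | target

## Summary

Total step count: 9.
Longest linear sequence: 7 steps (steps 3–9, from methyl orsellinate 6). The other branch is steps 1–2 and joins at step 8.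

Steps most likely to fail, each with a fallback:

**Step 8 (dianion metalation and hindered addition).** The lithium phenoxide may aggregate or the metalation may be incomplete or unselective, and a tetra-ortho-substituted carbinol has to form. The fallback sets out from 5 and comes back at 15, replacing the in-situ phenoxide by a discrete, non-directing silyl ether. Silylation of 5 with TIPSCl and imidazole in DMF gives triisopropyl[2-methoxy-4-[2-[3-methoxy-5-(methoxymethoxy)phenyl]ethyl]phenoxy]silane F2. Treatment with n-BuLi (1.1 equiv) and TMEDA in THF at 0 °C gives the single aryllithium [2-methoxy-6-(methoxymethoxy)-4-[2-[3-methoxy-4-(triisopropylsilyloxy)phenyl]ethyl]phenyl]lithium F3. Addition of F3 to aldehyde 13 at −78 °C gives the silyl-protected racemic carbinol F4. TBAF in THF at 0 °C removes the silyl group and returns 15.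

**Step 9 (one-pot hydrogenolysis of two benzyl ethers and a hindered carbinol, then MOM removal).** The crowded C–OH may resist the catalyst, and formaldehyde equivalents released under acid could alkylate the electron-rich rings. The fallback sets out from 15 and comes back at 17, separating an ionic deoxygenation from the debenzylation. Et3SiH (5 equiv) and TFA in CH2Cl2 at 0 °C → rt reduce the stabilised diarylmethyl cation and cleave the MOM acetal, the silane also trapping the methoxymethyl cation. This gives 2-[[4-(benzyloxy)-2-[2-[3-(benzyloxy)phenyl]ethyl]-6-methoxyphenyl]methyl]-5-[2-(4-hydroxy-3-methoxyphenyl)ethyl]-3-methoxyphenol F5. Neutral hydrogenolysis of F5 (H2, Pd/C, EtOAc–MeOH, rt) then gives 17.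

**Step 2 (hydroboration and B-alkyl Suzuki coupling with a free phenol).** The phenol consumes borane and the alkyl transfer may be sluggish. The fallback sets out from 2 and 3 and comes back at 5, building the two-carbon link by sp2–sp2 coupling and reducing afterwards. Heck coupling of 2 with 3 (Pd(OAc)2, P(o-tol)3, K2CO3, DMF, 100 °C) gives 2-methoxy-4-[(E)-2-[3-methoxy-5-(methoxymethoxy)phenyl]ethenyl]phenol F1. Hydrogenation of the alkene (H2, 5% Pd/C, EtOAc, rt; MOM and aryl ethers untouched) returns 5.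

## Further compounds

F1 | step 2 | 2-methoxy-4-[(E)-2-[3-methoxy-5-(methoxymethoxy)phenyl]ethenyl]phenol | COCOc1cc(/C=C/c2ccc(O)c(OC)c2)cc(OC)c1
F2 | step 8 | triisopropyl[2-methoxy-4-[2-[3-methoxy-5-(methoxymethoxy)phenyl]ethyl]phenoxy]silane | COCOc1cc(CCc2ccc(O[Si](C(C)C)(C(C)C)C(C)C)c(OC)c2)cc(OC)c1
F3 | step 8 | [2-methoxy-6-(methoxymethoxy)-4-[2-[3-methoxy-4-(triisopropylsilyloxy)phenyl]ethyl]phenyl]lithium | COCOc1cc(CCc2ccc(O[Si](C(C)C)(C(C)C)C(C)C)c(OC)c2)cc(OC)c1[Li]
F4 | step 8 | rac-[4-(benzyloxy)-2-[2-[3-(benzyloxy)phenyl]ethyl]-6-methoxyphenyl][2-methoxy-6-(methoxymethoxy)-4-[2-[3-methoxy-4-(triisopropylsilyloxy)phenyl]ethyl]phenyl]methanol | COCOc1cc(CCc2ccc(O[Si](C(C)C)(C(C)C)C(C)C)c(OC)c2)cc(OC)c1C(O)c1c(CCc2cccc(OCc3ccccc3)c2)cc(OCc2ccccc2)cc1OC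
F5 | step 9 | 2-[[4-(benzyloxy)-2-[2-[3-(benzyloxy)phenyl]ethyl]-6-methoxyphenyl]methyl]-5-[2-(4-hydroxy-3-methoxyphenyl)ethyl]-3-methoxyphenol | Oc1cc(CCc2ccc(O)c(OC)c2)cc(OC)c1Cc1c(CCc2cccc(OCc3ccccc3)c2)cc(OCc2ccccc2)cc1OC
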